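Ring A, the cyclohexane, is numbered from the CH carrying benzylic C7 (C1) through the methylidene carbon (C2), two CH2 groups (C3, C4) and CHBr (C5) to CMe2 (C6). The route rests on disconnecting C1–C2: C2 is a latent ketone and C1–C7–aryl a latent aryl alkyne whose sp carbon C1, beside quaternary C6, is open to an acyl radical. One 6-exo-dig radical hydroacylation thus builds ring A, the C2 carbonyl and a C1=C7 alkene ready for hydrogenation directed from C5. The precursor is an acyclic (4S)-4-silyloxy-5,5-dimethylhept-6-ynal bearing a 4-bromo-2,5-bis(pivaloyloxy)phenyl group on the alkyne.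

Key step: step 9

Remarks on the chemistry
- Abbreviations: pivaloyloxy = (2,2-dimethylpropanoyl)oxy; TBS = tert-butyldimethylsilyl.
- Design choice: the hydroquinone oxygens are carried as pivalates, not as alkyl ethers. An electron-poor arene should not be oxidised by the excited polyoxotungstate. It offers no O–CH3 hydrogens to the photocatalyst or, by 1,5-shift, to the C7 vinyl radical. It polarises the alkyne toward the nucleophilic acyl radical, and it is unmasked at the end by hydride instead of an oxidant.
- Design choice: the carbinol centre is set by catalytic reduction of a tert-alkyl/primary-alkyl ketone, a well-differentiated substrate type for oxazaborolidine catalysis.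
- Assumption: compound 14 is written as the Z isomer (aryl on the carbonyl side, away from C6). Any E isomer has the same constitution and converges in step 11, where C7 becomes CH2.
- Assumption: compounds 1, 4 and 7 are taken as catalogue chemicals.

Step 1
Reactants: 1 1-bromo-4-iodo-2,5-dimethoxybenzene
Product: 2 2-bromo-5-iodobenzene-1,4-diol
Conditions: BBr3 (2.5 equiv), CH2Cl2, −78 °C to rt; then H2O
Reagents that add atoms: none
Why: Lewis-acid cleavage of aryl methyl ethers (BBr3 demethylation) is routine on halogenated hydroquinone dimethyl ethers and should leave the C–Br and C–I bonds untouched.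

Step 2
Reactants: 2 2-bromo-5-iodobenzene-1,4-diol
Product: 3 2-bromo-5-iodo-1,4-phenylene bis(2,2-dimethylpropanoate)
Conditions: pivaloyl chloride, Et3N, DMAP (cat.), CH2Cl2, 0 °C to rt
Reagents that add atoms: pivaloyl chloride, CC(C)(C)C(Cl)=O
Why: DMAP-catalysed O-acylation of both phenols with an acid chloride should give a hindered, electron-poor diester that withstands the later palladium, borane, acid, fluoride and zinc/titanium steps.

Step 3
Reactants: 4 2,2-dimethylbut-3-ynoic acid
Product: 6 N-methoxy-N,2,2-trimethylbut-3-ynamide, via acyl imidazole 5 (not isolated)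
Conditions: 1,1'-carbonyldiimidazole, CH2Cl2, rt; then MeNH(OMe)·HCl, rt
Reagents that add atoms: N,O-dimethylhydroxylamine hydrochloride, CNOC.Cl
Why: Weinreb amide formation through an acyl imidazole (carbonyldiimidazole coupling) copes with the α,α-disubstituted acid and leaves the terminal alkyne alone.

Step 4
Reactants: 7 2-(2-bromoethyl)-1,3-dioxolane; 6 N-methoxy-N,2,2-trimethylbut-3-ynamide
Product: 9 1-(1,3-dioxolan-2-yl)-4,4-dimethylhex-5-yn-3-one, via Grignard reagent 8 (not isolated)
Conditions: 7 (3 equiv), Mg, THF, 25 °C; then 6, THF, 0 °C to rt; aq. NH4Cl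
Reagents that add atoms: none
Why: Weinreb ketone synthesis, in which the Grignard reagent (in excess, since one equivalent is spent on the acetylenic C–H) adds once to give a stable magnesium chelate that releases the ketone only on work-up, while the quaternary α-carbon rules out alkyne-to-allene isomerisation.

Step 5
Reactants: 9 1-(1,3-dioxolan-2-yl)-4,4-dimethylhex-5-yn-3-one; 3 2-bromo-5-iodo-1,4-phenylene bis(2,2-dimethylpropanoate)
Product: 10 6-[4-bromo-2,5-bis(pivaloyloxy)phenyl]-1-(1,3-dioxolan-2-yl)-4,4-dimethylhex-5-yn-3-one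
Conditions: PdCl2(PPh3)2 (2 mol%), CuI (4 mol%), Et3N, THF, rt, degassed
Reagents that add atoms: none
Why: Sonogashira coupling should occur only at the C–I bond at room temperature, leaving C–Br, the ketone, the acetal and the aryl esters intact.

Step 6
Reactants: 10 6-[4-bromo-2,5-bis(pivaloyloxy)phenyl]-1-(1,3-dioxolan-2-yl)-4,4-dimethylhex-5-yn-3-one
Product: 11 (3S)-6-[4-bromo-2,5-bis(pivaloyloxy)phenyl]-1-(1,3-dioxolan-2-yl)-4,4-dimethylhex-5-yn-3-ol
Conditions: (R)-1-methyl-3,3-diphenyltetrahydro-1H,3H-pyrrolo[1,2-c][1,3,2]oxazaborole (20 mol%), BH3·SMe2, THF, −20 °C; then MeOH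
Reagents that add atoms: none
Why: Corey–Bakshi–Shibata reduction, in which the catalyst tells the tertiary propargylic carbon (large) from the CH2 chain (small), so the (R)-catalyst should deliver hydride to the face giving the (S)-carbinol, as with tert-alkyl methyl ketones.

Step 7
Reactants: 11 (3S)-6-[4-bromo-2,5-bis(pivaloyloxy)phenyl]-1-(1,3-dioxolan-2-yl)-4,4-dimethylhex-5-yn-3-ol
Product: 12 (3S)-6-[4-bromo-2,5-bis(pivaloyloxy)phenyl]-1-(1,3-dioxolan-2-yl)-4,4-dimethylhex-5-yn-3-yl tert-butyldimethylsilyl ether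
Conditions: TBSOTf (1.3 equiv), 2,6-lutidine, CH2Cl2, −40 to 0 °C
Reagents that add atoms: tert-butyldimethylsilyl trifluoromethanesulfonate, CC(C)(C)[Si](C)(C)OS(=O)(=O)C(F)(F)F
Why: Silylation of the hindered neopentylic alcohol with a silyl triflate and a hindered pyridine base is fast at low temperature, where the dioxolane should not be attacked.

Step 8
Reactants: 12 (3S)-6-[4-bromo-2,5-bis(pivaloyloxy)phenyl]-1-(1,3-dioxolan-2-yl)-4,4-dimethylhex-5-yn-3-yl tert-butyldimethylsilyl ether
Product: 13 (4S)-7-[4-bromo-2,5-bis(pivaloyloxy)phenyl]-4-(tert-butyldimethylsilyloxy)-5,5-dimethylhept-6-ynal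
Conditions: TsOH·H2O (cat.), acetone/H2O 10:1, 40 °C
Reagents that add atoms: water, O
Why: Acid-catalysed acetal hydrolysis (transacetalisation to acetone) should free the aldehyde while the hindered secondary silyl ether and the aryl pivalates survive mild aqueous acid.

Step 9
Reactants: 13 (4S)-7-[4-bromo-2,5-bis(pivaloyloxy)phenyl]-4-(tert-butyldimethylsilyloxy)-5,5-dimethylhept-6-ynal
Product: 14 (2Z,4S)-2-{[4-bromo-2,5-bis(pivaloyloxy)phenyl]methylidene}-4-(tert-butyldimethylsilyloxy)-3,3-dimethylcyclohexan-1-one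
Conditions: (Bu4N)4[W10O32] (4 mol%), MeCN (0.02 M), 390 nm LEDs, argon, 25 °C
Reagents that add atoms: none
Why: Photoexcited decatungstate should abstract the formyl hydrogen, the most hydridic and accessible C–H (the arene is electron-poor and the C–H next to the silyloxy group is shielded), and the nucleophilic acyl radical at C2 then adds to alkyne carbon C1 to leave an aryl-conjugated vinyl radical at C7, which is quenched by hydrogen-atom return from the reduced polyoxotungstate or by chain transfer from a second aldehyde. The closest known reaction type is acyl-radical exo-dig cyclisation onto alkynes, established from acyl selenides and from alkynyl aldehydes under hydrogen-abstraction conditions, combined with decatungstate hydroacylation of π-systems by aliphatic aldehydes. Ring A closes in the 6-exo-dig mode, and only the C1–C2 bond is formed. No stereocentre is created: C5 passes through unchanged, and the alkene geometry is of no consequence because C7 becomes CH2 in step 11. The step needs 6-exo rather than 7-endo attack and ring closure faster than loss of CO from the primary acyl radical; aryl stabilisation of the vinyl radical, the open sp carbon beside quaternary C6 and the gem-dimethyl (Thorpe–Ingold) effect should secure both.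

Step 10
Reactants: 14 (2Z,4S)-2-{[4-bromo-2,5-bis(pivaloyloxy)phenyl]methylidene}-4-(tert-butyldimethylsilyloxy)-3,3-dimethylcyclohexan-1-one
Product: 15 (2Z,4S)-2-{[4-bromo-2,5-bis(pivaloyloxy)phenyl]methylidene}-4-hydroxy-3,3-dimethylcyclohexan-1-one
Conditions: 48% aq. HF, MeCN, 0 °C to rt
Reagents that add atoms: none
Why: Acidic fluoride desilylation should remove the silyl ether without touching the aryl pivalates, which basic fluoride sources could cleave.

Step 11
Reactants: 15 (2Z,4S)-2-{[4-bromo-2,5-bis(pivaloyloxy)phenyl]methylidene}-4-hydroxy-3,3-dimethylcyclohexan-1-one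
Product: 16 (2R,4S)-2-{[4-bromo-2,5-bis(pivaloyloxy)phenyl]methyl}-4-hydroxy-3,3-dimethylcyclohexan-1-one
Conditions: [Ir(cod)(PCy3)(py)]PF6 (10 mol%), H2 (1–5 bar), CH2Cl2, rt
Reagents that add atoms: none
Why: Hydroxyl-directed homogeneous hydrogenation, in which the homoallylic C5 hydroxyl binds the cationic iridium centre and H2 is delivered to the face of C1=C7 syn to oxygen, so that C1–H is cis and the benzyl group trans to the hydroxyl (C1 R in this ketone), the aryl bromide being inert to this catalyst.

Step 12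
Reactants: 16 (2R,4S)-2-{[4-bromo-2,5-bis(pivaloyloxy)phenyl]methyl}-4-hydroxy-3,3-dimethylcyclohexan-1-one
Product: 17 (1S,3S)-3-{[4-bromo-2,5-bis(pivaloyloxy)phenyl]methyl}-2,2-dimethyl-4-methylidenecyclohexan-1-ol
Conditions: Zn, CH2Br2, TiCl4, THF (reagent pre-formed, excess); then 16, CH2Cl2, 0 °C to rt
Reagents that add atoms: dibromomethane, BrCBr
Why: Takai–Lombardo methylenation is non-basic, so the enolisable ketone should become the exocyclic alkene without epimerising C1, and the reagent (in excess to allow for the free hydroxyl) does not attack esters.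

Step 13
Reactants: 17 (1S,3S)-3-{[4-bromo-2,5-bis(pivaloyloxy)phenyl]methyl}-2,2-dimethyl-4-methylidenecyclohexan-1-ol
Product: 18 2-bromo-5-{[(1S,3R)-3-bromo-2,2-dimethyl-6-methylidenecyclohexyl]methyl}-1,4-phenylene bis(2,2-dimethylpropanoate)
Conditions: CBr4, (n-C8H17)3P, 2,6-lutidine, toluene, 70 °C
Reagents that add atoms: tetrabromomethane, BrC(Br)(Br)Br
Why: Appel reaction with a trialkylphosphine, in which bromide displaces the oxyphosphonium group by SN2 with inversion at C5 (S to R) through the conformer with axial C5–O and equatorial benzyl, giving the cis, diequatorial bromide, while the lutidine buffer guards the acid-sensitive exocyclic alkene.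

Step 14
Reactants: 18 2-bromo-5-{[(1S,3R)-3-bromo-2,2-dimethyl-6-methylidenecyclohexyl]methyl}-1,4-phenylene bis(2,2-dimethylpropanoate)
Product: 19 cyclocymopol, 2-bromo-5-{[(1S,3R)-3-bromo-2,2-dimethyl-6-methylidenecyclohexyl]methyl}benzene-1,4-diol
Conditions: i-Bu2AlH (5 equiv), CH2Cl2, −78 °C; then aq. potassium sodium tartrate
Reagents that add atoms: none
Why: Reductive cleavage of the aryl pivalates by an aluminium hydride (ester reduction) at low temperature should free the hydroquinone without base or oxidant, conditions under which the hindered secondary bromide and the exocyclic alkene are stable.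

Compound list
1 | 1-bromo-4-iodo-2,5-dimethoxybenzene | COc1cc(Br)c(OC)cc1I | starting material
2 | 2-bromo-5-iodobenzene-1,4-diol | Oc1cc(Br)c(O)cc1I | intermediate
3 | 2-bromo-5-iodo-1,4-phenylene bis(2,2-dimethylpropanoate) | CC(C)(C)C(=O)Oc1cc(Br)c(OC(=O)C(C)(C)C)cc1I | intermediate
4 | 2,2-dimethylbut-3-ynoic acid | C#CC(C)(C)C(=O)O | starting material
5 | 1-(imidazol-1-yl)-2,2-dimethylbut-3-yn-1-one (acyl imidazole) | C#CC(C)(C)C(=O)n1ccnc1 | intermediate
6 | N-methoxy-N,2,2-trimethylbut-3-ynamide | C#CC(C)(C)C(=O)N(C)OC | intermediate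
7 | 2-(2-bromoethyl)-1,3-dioxolane | BrCCC1OCCO1 | starting material
8 | [2-(1,3-dioxolan-2-yl)ethyl]magnesium bromide (Grignard reagent) | Br[Mg]CCC1OCCO1 | intermediate
9 | 1-(1,3-dioxolan-2-yl)-4,4-dimethylhex-5-yn-3-one | C#CC(C)(C)C(=O)CCC1OCCO1 | intermediate
10 | 6-[4-bromo-2,5-bis(pivaloyloxy)phenyl]-1-(1,3-dioxolan-2-yl)-4,4-dimethylhex-5-yn-3-one | O=C(CCC1OCCO1)C(C)(C)C#Cc1cc(OC(=O)C(C)(C)C)c(Br)cc1OC(=O)C(C)(C)C | intermediate
11 | (3S)-6-[4-bromo-2,5-bis(pivaloyloxy)phenyl]-1-(1,3-dioxolan-2-yl)-4,4-dimethylhex-5-yn-3-ol | O1CCOC1CC[C@H](O)C(C)(C)C#Cc1cc(OC(=O)C(C)(C)C)c(Br)cc1OC(=O)C(C)(C)C | intermediate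
12 | (3S)-6-[4-bromo-2,5-bis(pivaloyloxy)phenyl]-1-(1,3-dioxolan-2-yl)-4,4-dimethylhex-5-yn-3-yl tert-butyldimethylsilyl ether | O1CCOC1CC[C@H](O[Si](C)(C)C(C)(C)C)C(C)(C)C#Cc1cc(OC(=O)C(C)(C)C)c(Br)cc1OC(=O)C(C)(C)C | intermediate
13 | (4S)-7-[4-bromo-2,5-bis(pivaloyloxy)phenyl]-4-(tert-butyldimethylsilyloxy)-5,5-dimethylhept-6-ynal | O=CCC[C@H](O[Si](C)(C)C(C)(C)C)C(C)(C)C#Cc1cc(OC(=O)C(C)(C)C)c(Br)cc1OC(=O)C(C)(C)C | intermediate
14 | (2Z,4S)-2-{[4-bromo-2,5-bis(pivaloyloxy)phenyl]methylidene}-4-(tert-butyldimethylsilyloxy)-3,3-dimethylcyclohexan-1-one | O=C1CC[C@H](O[Si](C)(C)C(C)(C)C)C(C)(C)/C1=C/c1cc(OC(=O)C(C)(C)C)c(Br)cc1OC(=O)C(C)(C)C | intermediate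
15 | (2Z,4S)-2-{[4-bromo-2,5-bis(pivaloyloxy)phenyl]methylidene}-4-hydroxy-3,3-dimethylcyclohexan-1-one | O=C1CC[C@H](O)C(C)(C)/C1=C/c1cc(OC(=O)C(C)(C)C)c(Br)cc1OC(=O)C(C)(C)C | intermediate
16 | (2R,4S)-2-{[4-bromo-2,5-bis(pivaloyloxy)phenyl]methyl}-4-hydroxy-3,3-dimethylcyclohexan-1-one | O=C1CC[C@H](O)C(C)(C)[C@H]1Cc1cc(OC(=O)C(C)(C)C)c(Br)cc1OC(=O)C(C)(C)C | intermediate
17 | (1S,3S)-3-{[4-bromo-2,5-bis(pivaloyloxy)phenyl]methyl}-2,2-dimethyl-4-methylidenecyclohexan-1-ol | C=C1CC[C@H](O)C(C)(C)[C@H]1Cc1cc(OC(=O)C(C)(C)C)c(Br)cc1OC(=O)C(C)(C)C | intermediate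
18 | 2-bromo-5-{[(1S,3R)-3-bromo-2,2-dimethyl-6-methylidenecyclohexyl]methyl}-1,4-phenylene bis(2,2-dimethylpropanoate) | C=C1CC[C@@H](Br)C(C)(C)[C@H]1Cc1cc(OC(=O)C(C)(C)C)c(Br)cc1OC(=O)C(C)(C)C | intermediate
19 | cyclocymopol, 2-bromo-5-{[(1S,3R)-3-bromo-2,2-dimethyl-6-methylidenecyclohexyl]methyl}benzene-1,4-diol | C=C1CC[C@@H](Br)C(C)(C)[C@H]1Cc1cc(O)c(Br)cc1O | target

Total step count: 14.
Longest linear sequence: 12 (steps 3 to 14, from acid 4). Aryl iodide 3 is made in two steps off the main line and enters at step 5; bromoacetal 7 enters at step 4.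

Steps most likely to fail

1. Step 9 (key step). Hydrogen abstraction may be inefficient if substrate or product competes for the excited catalyst. Quenching of the C7 vinyl radical may be slow, leading to oligomerisation. Part of the acyl radical may lose CO before ring closure. The fallback sets out from aldehyde 13 and returns at 14. Chlorite oxidation (NaClO2, NaH2PO4, 2-methylbut-2-ene, t-BuOH/H2O) should give (4S)-7-[4-bromo-2,5-bis(pivaloyloxy)phenyl]-4-(tert-butyldimethylsilyloxy)-5,5-dimethylhept-6-ynoic acid F1. Diphenyl diselenide and Bu3P in CH2Cl2 should convert this into Se-phenyl (4S)-7-[4-bromo-2,5-bis(pivaloyloxy)phenyl]-4-(tert-butyldimethylsilyloxy)-5,5-dimethylhept-6-yneselenoate F2. Slow addition of (Me3Si)3SiH and AIBN in benzene at 80 °C then generates the same acyl radical by selenium abstraction, which is faster than attack on the aryl bromide. The radical closes 6-exo-dig, and the silane, present in stoichiometric amount, reduces the vinyl radical to give 14.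

2. Step 13. Substitution at the neopentylic C5 may be slow, so that elimination toward C4 or ionisation with a 1,2-methyl shift from C6 competes. The fallback sets out from alcohol 17 and returns at 18. Activation is separated from displacement: ClCH2SO2Cl and pyridine in CH2Cl2 at 0 °C should give the isolable (1S,3S)-3-{[4-bromo-2,5-bis(pivaloyloxy)phenyl]methyl}-2,2-dimethyl-4-methylidenecyclohexyl chloromethanesulfonate F3. This sulfonate is far more reactive toward SN2 than a tosylate; LiBr in DMF at 50 °C should displace it with inversion to give 18.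

3. Step 11. The catalyst may deactivate before the hindered trisubstituted alkene is reduced, or facial selectivity may erode through competing coordination of the ketone or ester carbonyls. The fallback sets out from silyl ether 14 (taken as one geometrical isomer) and returns at 16. Substrate direction is replaced by reagent control: asymmetric hydrogenation with a chiral iridium phosphine–oxazoline complex, [Ir(cod)(L)][B(C6H3(CF3)2)4] with L = 4-tert-butyl-2-[2-(diphenylphosphino)phenyl]-4,5-dihydrooxazole (H2 50 bar, CH2Cl2). This catalyst class is established for exocyclic α-arylidene ketones; the ligand enantiomer that matches the C5 centre would be chosen by trial. It should give (2R,4S)-2-{[4-bromo-2,5-bis(pivaloyloxy)phenyl]methyl}-4-(tert-butyldimethylsilyloxy)-3,3-dimethylcyclohexan-1-one F4, and 48% aq. HF in MeCN then frees 16.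

Further compounds
F1 | step 9 | (4S)-7-[4-bromo-2,5-bis(pivaloyloxy)phenyl]-4-(tert-butyldimethylsilyloxy)-5,5-dimethylhept-6-ynoic acid | OC(=O)CC[C@H](O[Si](C)(C)C(C)(C)C)C(C)(C)C#Cc1cc(OC(=O)C(C)(C)C)c(Br)cc1OC(=O)C(C)(C)C
F2 | step 9 | Se-phenyl (4S)-7-[4-bromo-2,5-bis(pivaloyloxy)phenyl]-4-(tert-butyldimethylsilyloxy)-5,5-dimethylhept-6-yneselenoate | O=C([Se]c1ccccc1)CC[C@H](O[Si](C)(C)C(C)(C)C)C(C)(C)C#Cc1cc(OC(=O)C(C)(C)C)c(Br)cc1OC(=O)C(C)(C)C
F3 | step 13 | (1S,3S)-3-{[4-bromo-2,5-bis(pivaloyloxy)phenyl]methyl}-2,2-dimethyl-4-methylidenecyclohexyl chloromethanesulfonate | C=C1CC[C@H](OS(=O)(=O)CCl)C(C)(C)[C@H]1Cc1cc(OC(=O)C(C)(C)C)c(Br)cc1OC(=O)C(C)(C)C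
F4 | step 11 | (2R,4S)-2-{[4-bromo-2,5-bis(pivaloyloxy)phenyl]methyl}-4-(tert-butyldimethylsilyloxy)-3,3-dimethylcyclohexan-1-one | O=C1CC[C@H](O[Si](C)(C)C(C)(C)C)C(C)(C)[C@H]1Cc1cc(OC(=O)C(C)(C)C)c(Br)cc1OC(=O)C(C)(C)C
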